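**Retrosynthetic overview**

1. The carboxylic acid comes from a protected primary alcohol; the 1,2-dioxane is closed last by iodonium-induced 6-exo cyclisation of a secondary hydroperoxide onto a trisubstituted alkene, then C–I reduction.
2. That alkene comes from cross-metathesis of an allyl-bearing bicyclic western half with an eastern 2-methyl-1-alkene carrying the peroxide (as a peroxyketal) and the C-2/C-3 stereodiad (syn-aldol, then SN2 peroxidation with inversion).
3. Western half: the ring-fusion alkene and the allylic quaternary centre arise together from a hydride-terminated Wagner–Meerwein 1,2-methyl shift of a tertiary allyl carbinol in a trans-decalin that carries a C7=C8 double bond (key step).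
4. The carbinol comes from allyl addition to a β,γ-unsaturated trans-decalone; the decalone comes from iron-hydride radical–polar crossover annulation of 2-methylcyclohex-2-enone with 4-methylpent-4-enal, resolved as a camphorsulfonate that is also the leaving group.
5. Ring order: ring B (bought) → ring A (annulation) → skeletal 1,2-shift → 1,2-dioxane (last).

Assumption: 1, 2 and 12 are bought as such; locants in names are naphthalene or 1,2-dioxane locants; the carbinol configurations drawn for 3 and 8 are the expected ones and do not matter, because those centres become sp2 later.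

**Route**

Step 1
Reactants: 1 2-methylcyclohex-2-en-1-one; 2 4-methylpent-4-enal
Product: 3 rac-(4aS,8S,8aR)-8-hydroxy-5,5,8a-trimethyloctahydronaphthalen-1(2H)-one
Conditions: Fe(acac)3 (30 mol %), PhSiH3 (2.5 equiv), EtOH/(CH2OH)2 5:1, 0 → 23 °C
Reagents that add atoms: none
Why: Iron-hydride HAT to the 1,1-disubstituted alkene of 2 gives a tertiary radical that adds (Giese) to C-3 of 1, and the resulting iron enolate closes ring A by intramolecular aldol onto the tethered aldehyde (radical–polar crossover annulation), which is expected to give the trans ring fusion (angular methyl anti to H-4a) as a racemate.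

Step 2
Reactants: 3 rac-(4aS,8S,8aR)-8-hydroxy-5,5,8a-trimethyloctahydronaphthalen-1(2H)-one
Product: 4 (1S,4aS,8aR)-4,4,8a-trimethyl-8-oxodecahydronaphthalen-1-yl (1S)-camphor-10-sulfonate
Conditions: (1S)-camphor-10-sulfonyl chloride, Et3N, DMAP (cat.), CH2Cl2, 0 °C; then separation of the two diastereomers (crystallisation, SiO2)
Reagents that add atoms: (1S)-(+)-camphor-10-sulfonyl chloride, CC1(C)[C@@H]2CC[C@@]1(CS(=O)(=O)Cl)C(=O)C2
Why: Sulfonylation through the sulfene reaches the hindered neopentylic alcohol and turns the racemate into two separable diastereomeric sulfonates (classical resolution, at most 50 %), so the absolute configuration at C-4a/C-8a is fixed here while the hydroxyl is activated for elimination.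

Step 3
Reactants: 4 (1S,4aS,8aR)-4,4,8a-trimethyl-8-oxodecahydronaphthalen-1-yl (1S)-camphor-10-sulfonate
Product: 5 (4aS,8aS)-5,5,8a-trimethyl-3,4,4a,5,6,8a-hexahydronaphthalen-1(2H)-one
Conditions: DBU, toluene, 110 °C
Reagents that add atoms: none
Why: E2 elimination of the sulfonate can only go away from the quaternary C-8a, so the β,γ-unsaturated ketone forms regiospecifically and the two stereocentres are untouched (sulfonate elimination with a non-nucleophilic base).

Step 4
Reactants: 5 (4aS,8aS)-5,5,8a-trimethyl-3,4,4a,5,6,8a-hexahydronaphthalen-1(2H)-one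
Product: 7 (2R,4aS,8aS)-2,5,5,8a-tetramethyl-3,4,4a,5,6,8a-hexahydronaphthalen-1(2H)-one, via lithium enolate 6 (not isolated)
Conditions: LiN(iPr)2, THF, −78 °C; MeI, −78 → 0 °C; then K2CO3, MeOH, 23 °C
Reagents that add atoms: iodomethane, CI
Why: C-2 is the only enolisable position, methylation occurs anti to the axial angular methyl, and the basic equilibration leaves the thermodynamically favoured equatorial 2-methyl epimer (2R) (ketone α-alkylation and epimerisation).

Step 5
Reactants: 7 (2R,4aS,8aS)-2,5,5,8a-tetramethyl-3,4,4a,5,6,8a-hexahydronaphthalen-1(2H)-one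
Product: 8 (1S,2R,4aS,8aS)-1-allyl-2,5,5,8a-tetramethyl-1,2,3,4,4a,5,6,8a-octahydronaphthalen-1-ol
Conditions: CH2=CHCH2MgBr, Et2O, −78 → 0 °C; aq NH4Cl
Reagents that add atoms: allylmagnesium bromide, C=CC[Mg]Br
Why: Allyl Grignard reagents add to hindered, enolisable ketones through a cyclic transition state without enolisation (Grignard 1,2-addition, allyl expected anti to the angular methyl), and the carbinol configuration is irrelevant because C-1 is ionised in the next step.

Step 6
Reactants: 8 (1S,2R,4aS,8aS)-1-allyl-2,5,5,8a-tetramethyl-1,2,3,4,4a,5,6,8a-octahydronaphthalen-1-ol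
Product: 11 (1R,2R,4aS)-1-allyl-1,2,5,5-tetramethyl-1,2,3,4,4a,5,6,7-octahydronaphthalene, via tertiary carbocation 9 (not isolated), via allyl cation 10 (not isolated)
Conditions: Et3SiH (5 equiv), BF3·OEt2 (1.5 equiv), CH2Cl2, −78 → −40 °C
Reagents that add atoms: none
Why: Proposed new method: a hydride-terminated (reductive) Wagner–Meerwein transposition in which BF3 ionises the tertiary carbinol, the axial C-8a methyl (its σ bond parallel to the empty p orbital at C-1 and to the C7=C8 π system) migrates suprafacially to C-1 and so sets the quaternary centre (1R, methyl on the former angular-methyl face) while forming tertiary allyl cation 10, and Et3SiH then delivers hydride to the unhindered secondary terminus C-7 so that the alkene ends at C8=C8a and H-4a is never at risk; the closest known chemistry is the BF3-mediated labdane/drimane-to-halimane methyl shift (which ends by unselective E1 loss) combined with Kursanov–Parnes ionic hydrogenation of allyl cations.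

Step 7
Reactants: 12 propanoyl chloride
Product: 13 (S)-4-benzyl-3-propanoyloxazolidin-2-one
Conditions: (S)-4-benzyloxazolidin-2-one, n-BuLi, THF, −78 °C; then 12, −78 → 0 °C
Reagents that add atoms: (S)-4-benzyloxazolidin-2-one, O=C1N[C@@H](Cc2ccccc2)CO1
Why: N-Acylation of the lithiated oxazolidinone attaches the propionate unit to the Evans auxiliary; no new stereocentre is formed.

Step 8
Reactants: 13 (S)-4-benzyl-3-propanoyloxazolidin-2-one; 2 4-methylpent-4-enal
Product: 15 (S)-4-benzyl-3-[(2S,3R)-3-hydroxy-2,6-dimethylhept-6-enoyl]oxazolidin-2-one, via boron enolate 14 (not isolated)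
Conditions: Bu2BOTf, iPr2NEt, CH2Cl2, −78 → 0 °C; then 2, −78 → 0 °C; pH 7 buffer, MeOH, H2O2
Reagents that add atoms: none
Why: Evans syn-aldol: the Z-boron enolate reacts through a Zimmerman–Traxler chair with the auxiliary shielding one face, setting (2S,3R), i.e. the final C-2 methyl centre and a C-3 carbinol of the configuration needed for later inversion.

Step 9
Reactants: 15 (S)-4-benzyl-3-[(2S,3R)-3-hydroxy-2,6-dimethylhept-6-enoyl]oxazolidin-2-one
Product: 16 (2R,3R)-2,6-dimethylhept-6-ene-1,3-diol
Conditions: LiBH4, MeOH (1 equiv), THF, 0 °C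
Reagents that add atoms: none
Why: Reductive cleavage of the imide with LiBH4 releases the auxiliary and gives the 1,3-diol without epimerisation (the descriptor at C-2 changes only because of CIP priorities).

Step 10
Reactants: 16 (2R,3R)-2,6-dimethylhept-6-ene-1,3-diol
Product: 18 (2R,3R)-1-[(tert-butyldimethylsilyl)oxy]-2,6-dimethylhept-6-en-3-yl methanesulfonate, via silyl ether 17 (not isolated)
Conditions: TBSCl, imidazole, CH2Cl2, −20 °C; then Et3N, MsCl, 0 °C (one pot)
Reagents that add atoms: tert-butyldimethylsilyl chloride, CC(C)(C)[Si](C)(C)Cl; methanesulfonyl chloride, CS(=O)(=O)Cl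
Why: The primary hydroxyl is silylated selectively on steric grounds and the remaining secondary hydroxyl is mesylated with retention (O–S bond formation only).

Step 11
Reactants: 18 (2R,3R)-1-[(tert-butyldimethylsilyl)oxy]-2,6-dimethylhept-6-en-3-yl methanesulfonate
Product: 19 tert-butyl{[(2R,3S)-3-[(2-methoxypropan-2-yl)peroxy]-2,6-dimethylhept-6-en-1-yl]oxy}dimethylsilane
Conditions: 2-methoxypropan-2-yl hydroperoxide, CsOH·H2O, DMF, 0 → 23 °C
Reagents that add atoms: 2-methoxypropan-2-yl hydroperoxide, COC(C)(C)OO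
Why: SN2 alkylation of the caesium peroxide anion by the secondary mesylate proceeds with inversion and sets the peroxide-bearing carbon (3S, the dioxane C-3 of the target) anti to the 2-methyl group; the silyl ether blocks β-elimination pathways that an ester would open.

Step 12
Reactants: 11 (1R,2R,4aS)-1-allyl-1,2,5,5-tetramethyl-1,2,3,4,4a,5,6,7-octahydronaphthalene; 19 tert-butyl{[(2R,3S)-3-[(2-methoxypropan-2-yl)peroxy]-2,6-dimethylhept-6-en-1-yl]oxy}dimethylsilane
Product: 20 tert-butyl({(2R,3S)-3-[(2-methoxypropan-2-yl)peroxy]-2,6-dimethyl-8-[(1R,2R,4aS)-1,2,5,5-tetramethyl-1,2,3,4,4a,5,6,7-octahydronaphthalen-1-yl]oct-6-en-1-yl}oxy)dimethylsilane (E/Z mixture)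
Conditions: second-generation Hoveyda–Grubbs catalyst (10 mol %), 19 (3 equiv), CH2Cl2, 40 °C
Reagents that add atoms: none
Why: Olefin cross-metathesis of the terminal allyl group with the non-dimerising 1,1-disubstituted alkene gives the trisubstituted alkene with loss of ethylene; the hindered ring alkene and the dialkyl peroxyketal are inert, and the E/Z ratio does not matter for the next step.

Step 13
Reactants: 20 tert-butyl({(2R,3S)-3-[(2-methoxypropan-2-yl)peroxy]-2,6-dimethyl-8-[(1R,2R,4aS)-1,2,5,5-tetramethyl-1,2,3,4,4a,5,6,7-octahydronaphthalen-1-yl]oct-6-en-1-yl}oxy)dimethylsilane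
Product: 22 tert-butyl{(2R)-2-[(3S)-6-{1-iodo-2-[(1R,2R,4aS)-1,2,5,5-tetramethyl-1,2,3,4,4a,5,6,7-octahydronaphthalen-1-yl]ethyl}-6-methyl-1,2-dioxan-3-yl]propoxy}dimethylsilane (6-methyl cis to the C-3 side chain; iodide epimers), via hydroperoxide 21 (not isolated)
Conditions: PPTS (cat.), MeOH, 0 °C; evaporate; N-iodosuccinimide, CH2Cl2, −78 → −40 °C, dark
Reagents that add atoms: N-iodosuccinimide, O=C1CCC(=O)N1I
Why: Methanolysis frees the hydroperoxide, which attacks the iodonium ion at the tertiary carbon (6-exo, Markovnikov, anti addition: iodoperoxycyclisation) through a chair transition state with the C-3 substituent and the bulky iodoalkyl branch equatorial and the methyl axial, which sets the quaternary peroxide carbon as in the target (6R after deiodination, expected dr about 5:1, minor epimer removed by chromatography); both alkene isomers converge on the same C-6 configuration.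

Step 14
Reactants: 22 the iodo-1,2-dioxane from step 13
Product: 23 tert-butyl{(2R)-2-[(3S,6R)-6-methyl-6-{2-[(1R,2R,4aS)-1,2,5,5-tetramethyl-1,2,3,4,4a,5,6,7-octahydronaphthalen-1-yl]ethyl}-1,2-dioxan-3-yl]propoxy}dimethylsilane
Conditions: Bu3SnH (3 equiv), Et3B (20 mol %), air, toluene, 0 °C
Reagents that add atoms: none
Why: Radical hydrodeiodination at high stannane concentration traps the secondary radical by hydrogen transfer faster than it can attack the O–O bond, removing the only unwanted stereocentre and leaving the dioxane intact.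

Step 15
Reactants: 23 tert-butyl{(2R)-2-[(3S,6R)-6-methyl-6-{2-[(1R,2R,4aS)-1,2,5,5-tetramethyl-1,2,3,4,4a,5,6,7-octahydronaphthalen-1-yl]ethyl}-1,2-dioxan-3-yl]propoxy}dimethylsilane
Product: 25 mycaperoxide H, (2S)-2-[(3S,6R)-6-methyl-6-{2-[(1R,2R,4aS)-1,2,5,5-tetramethyl-1,2,3,4,4a,5,6,7-octahydronaphthalen-1-yl]ethyl}-1,2-dioxan-3-yl]propanoic acid, via primary alcohol 24 (not isolated)
Conditions: HF·pyridine, THF, 0 °C; then TEMPO (20 mol %), PhI(OAc)2 (2.5 equiv), MeCN/pH 7 buffer, 0 → 23 °C
Reagents that add atoms: water, O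
Why: Fluoride desilylation followed by buffered oxoammonium (TEMPO/PhI(OAc)2) oxidation takes the primary alcohol through the aldehyde hydrate to the acid without acid or base strong enough to epimerise C-2, open the peroxide or move the ring alkene.

**Compound list**

1 | 2-methylcyclohex-2-en-1-one | CC1=CCCCC1=O | starting material
2 | 4-methylpent-4-enal | CC(=C)CCC=O | starting material
3 | rac-(4aS,8S,8aR)-8-hydroxy-5,5,8a-trimethyloctahydronaphthalen-1(2H)-one (racemate; the enantiomer carried on is drawn) | O=C1CCC[C@H]2C(C)(C)CC[C@H](O)[C@]12C | intermediate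
4 | (1S,4aS,8aR)-4,4,8a-trimethyl-8-oxodecahydronaphthalen-1-yl (1S)-camphor-10-sulfonate | O=C1CCC[C@H]2C(C)(C)CC[C@H](OS(=O)(=O)C[C@]34CC[C@H](CC3=O)C4(C)C)[C@]12C | intermediate
5 | (4aS,8aS)-5,5,8a-trimethyl-3,4,4a,5,6,8a-hexahydronaphthalen-1(2H)-one | O=C1CCC[C@H]2C(C)(C)CC=C[C@]12C | intermediate
6 | lithium enolate of 5 (not isolated) | [Li+].[O-]C1=CCC[C@H]2C(C)(C)CC=C[C@]12C | intermediate
7 | (2R,4aS,8aS)-2,5,5,8a-tetramethyl-3,4,4a,5,6,8a-hexahydronaphthalen-1(2H)-one | O=C1[C@H](C)CC[C@H]2C(C)(C)CC=C[C@]12C | intermediate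
8 | (1S,2R,4aS,8aS)-1-allyl-2,5,5,8a-tetramethyl-1,2,3,4,4a,5,6,8a-octahydronaphthalen-1-ol | C=CC[C@]1(O)[C@H](C)CC[C@H]2C(C)(C)CC=C[C@]12C | intermediate
9 | tertiary carbocation at C-1 of 8 (not isolated) | C=CC[C+]1[C@H](C)CC[C@H]2C(C)(C)CC=C[C@]12C | intermediate
10 | allyl cation C8a–C8–C7 after the 1,2-methyl shift (not isolated) | C=CC[C@@]1(C)[C+]2C=CCC(C)(C)[C@@H]2CC[C@H]1C | intermediate
11 | (1R,2R,4aS)-1-allyl-1,2,5,5-tetramethyl-1,2,3,4,4a,5,6,7-octahydronaphthalene | C=CC[C@@]1(C)C2=CCCC(C)(C)[C@@H]2CC[C@H]1C | intermediate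
12 | propanoyl chloride | CCC(=O)Cl | starting material
13 | (S)-4-benzyl-3-propanoyloxazolidin-2-one | CCC(=O)N1[C@@H](Cc2ccccc2)COC1=O | intermediate
14 | Z-dibutylboron enolate of 13 (not isolated) | C/C=C(\OB(CCCC)CCCC)N1[C@@H](Cc2ccccc2)COC1=O | intermediate
15 | (S)-4-benzyl-3-[(2S,3R)-3-hydroxy-2,6-dimethylhept-6-enoyl]oxazolidin-2-one | C=C(C)CC[C@@H](O)[C@H](C)C(=O)N1[C@@H](Cc2ccccc2)COC1=O | intermediate
16 | (2R,3R)-2,6-dimethylhept-6-ene-1,3-diol | C=C(C)CC[C@@H](O)[C@H](C)CO | intermediate
17 | (2R,3R)-1-[(tert-butyldimethylsilyl)oxy]-2,6-dimethylhept-6-en-3-ol (not isolated) | C=C(C)CC[C@@H](O)[C@H](C)CO[Si](C)(C)C(C)(C)C | intermediate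
18 | (2R,3R)-1-[(tert-butyldimethylsilyl)oxy]-2,6-dimethylhept-6-en-3-yl methanesulfonate | C=C(C)CC[C@@H](OS(C)(=O)=O)[C@H](C)CO[Si](C)(C)C(C)(C)C | intermediate
19 | tert-butyl{[(2R,3S)-3-[(2-methoxypropan-2-yl)peroxy]-2,6-dimethylhept-6-en-1-yl]oxy}dimethylsilane | C=C(C)CC[C@H](OOC(C)(C)OC)[C@H](C)CO[Si](C)(C)C(C)(C)C | intermediate
20 | cross-metathesis product, E isomer drawn (E/Z mixture) | CC(C)(C)[Si](C)(C)OC[C@@H](C)[C@H](CC/C(C)=C/C[C@@]1(C)C2=CCCC(C)(C)[C@@H]2CC[C@H]1C)OOC(C)(C)OC | intermediate
21 | hydroperoxide from 20 (not isolated) | CC(C)(C)[Si](C)(C)OC[C@@H](C)[C@H](CC/C(C)=C/C[C@@]1(C)C2=CCCC(C)(C)[C@@H]2CC[C@H]1C)OO | intermediate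
22 | iodo-1,2-dioxane (iodide epimers, C–I centre left open) | C[C@H](CO[Si](C)(C)C(C)(C)C)[C@@H]1CC[C@@](C)(C(I)C[C@@]2(C)C3=CCCC(C)(C)[C@@H]3CC[C@H]2C)OO1 | intermediate
23 | tert-butyl{(2R)-2-[(3S,6R)-6-methyl-6-{2-[(1R,2R,4aS)-1,2,5,5-tetramethyl-1,2,3,4,4a,5,6,7-octahydronaphthalen-1-yl]ethyl}-1,2-dioxan-3-yl]propoxy}dimethylsilane | C[C@H](CO[Si](C)(C)C(C)(C)C)[C@@H]1CC[C@@](C)(CC[C@@]2(C)C3=CCCC(C)(C)[C@@H]3CC[C@H]2C)OO1 | intermediate
24 | (2R)-2-[(3S,6R)-6-methyl-6-{2-[(1R,2R,4aS)-1,2,5,5-tetramethyl-1,2,3,4,4a,5,6,7-octahydronaphthalen-1-yl]ethyl}-1,2-dioxan-3-yl]propan-1-ol (not isolated) | C[C@H](CO)[C@@H]1CC[C@@](C)(CC[C@@]2(C)C3=CCCC(C)(C)[C@@H]3CC[C@H]2C)OO1 | intermediate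
25 | mycaperoxide H | C[C@H](C(=O)O)[C@@H]1CC[C@@](C)(CC[C@@]2(C)C3=CCCC(C)(C)[C@@H]3CC[C@H]2C)OO1 | target

**Step count and risks**

Total: 15 steps. Longest linear sequence: 10 steps (steps 1–6, then 12–15); the eastern branch (steps 7–11) joins at step 12.

The three steps most likely to fail:

Step 6 (the proposed new reductive methyl shift). The risks are direct reduction of cation 9 before migration, proton loss from 10 to dienes, and over-reduction of the product alkene. The fallback uses known chemistry, sets out from 7 and comes back at 11. The C7=C8 bond of 7 is hydrogenated (H2, Pd/C, EtOAc) to (2R,4aS,8aS)-2,5,5,8a-tetramethyloctahydronaphthalen-1(2H)-one F1. Addition of CH2=CHCH2MgBr gives (1S,2R,4aS,8aS)-1-allyl-2,5,5,8a-tetramethyldecahydronaphthalen-1-ol F2. F2 is then put through the classical acid-mediated dehydrative 1,2-methyl shift with E1 termination (BF3·OEt2, CH2Cl2, −78 → 0 °C). This gives 11 together with its tetrasubstituted isomer (1R,2R)-1-allyl-1,2,5,5-tetramethyl-1,2,3,4,5,6,7,8-octahydronaphthalene F3, and the two are separated on AgNO3-impregnated silica. The price is regioselectivity, not stereochemistry, since the shift is still suprafacial.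

Step 12 (cross-metathesis of a hindered allyl group with a 1,1-disubstituted alkene that carries a peroxyketal). The risks are slow turnover and catalyst decay by the O–O group. The fallback sets out from 11 and 18 and comes back at 20: the metathesis is run with the peroxide-free mesylate 18 under the same catalyst to give (2R,3R)-1-[(tert-butyldimethylsilyl)oxy]-2,6-dimethyl-8-[(1R,2R,4aS)-1,2,5,5-tetramethyl-1,2,3,4,4a,5,6,7-octahydronaphthalen-1-yl]oct-6-en-3-yl methanesulfonate F4, and the peroxyketal is installed afterwards by the displacement of step 11 (2-methoxypropan-2-yl hydroperoxide, CsOH·H2O, DMF), so that no peroxide meets the ruthenium catalyst.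

Step 13 (iodoperoxycyclisation). The risks are modest facial selectivity at the quaternary peroxide carbon (methyl versus CH(I)CH2R is the only bias) and acid- or iodine-induced decay of the secondary hydroperoxide. The fallback sets out from 20 and comes back at 23, bypassing 22. After the same methanolysis to 21, kinetic iodonium capture is replaced by reversible, thermodynamically controlled cycloperoxymercuration (Hg(OCOCF3)2, CH2Cl2, 0 °C; then KBr), which lets the bulky mercurio-alkyl branch settle equatorial and gives the C-1′ bromomercurio analogue of 22 F5. Hydride demercuration (NaBH4, aq NaOH, 0 °C) then gives 23 directly.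

Further compounds
F1 | step 6 | (2R,4aS,8aS)-2,5,5,8a-tetramethyloctahydronaphthalen-1(2H)-one | O=C1[C@H](C)CC[C@H]2C(C)(C)CCC[C@]12C
F2 | step 6 | (1S,2R,4aS,8aS)-1-allyl-2,5,5,8a-tetramethyldecahydronaphthalen-1-ol | C=CC[C@]1(O)[C@H](C)CC[C@H]2C(C)(C)CCC[C@]12C
F3 | step 6 | (1R,2R)-1-allyl-1,2,5,5-tetramethyl-1,2,3,4,5,6,7,8-octahydronaphthalene | C=CC[C@]1(C)[C@H](C)CCC2=C1CCCC2(C)C
F4 | step 12 | (2R,3R)-1-[(tert-butyldimethylsilyl)oxy]-2,6-dimethyl-8-[(1R,2R,4aS)-1,2,5,5-tetramethyl-1,2,3,4,4a,5,6,7-octahydronaphthalen-1-yl]oct-6-en-3-yl methanesulfonate | CC(C)(C)[Si](C)(C)OC[C@@H](C)[C@@H](CC/C(C)=C/C[C@@]1(C)C2=CCCC(C)(C)[C@@H]2CC[C@H]1C)OS(C)(=O)=O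
F5 | step 13 | C-1′ bromomercurio analogue of 22 | C[C@H](CO[Si](C)(C)C(C)(C)C)[C@@H]1CC[C@@](C)(C([Hg]Br)C[C@@]2(C)C3=CCCC(C)(C)[C@@H]3CC[C@H]2C)OO1
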